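**Plan**
- Retrosynthetic cuts, in order: the four O–Si bonds; the C1''–C2'' bond between the benzylic CH2 on C6 and the vinylic CH of the side chain; the C2–C1' bond joining ring B to the pyranone; the C6–CH2 bond; in the side chain the C1–B/I bond, the alkyne C–CH3 bond and the carbinol C–H bond.
- Enabling feature: the benzylic CH2 sits on C6 of ring A between O5 and O7 (O1 para), so a C6–CH2–O unit is a latent ortho-quinone methide (exocyclic C6=CH2, C5=O). It is stored as a 1,3-dioxine (acetonide) ring across O5 and the C6 methylene and opened only in the coupling flask, where boron tethers the alkenyl group to O5.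
- Forward order: the preformed A/C chromone is functionalised at C6 (5-OH-directed iodination, Stille hydroxymethylation, acetonide); ring B is added to C2 by asymmetric conjugate arylation (chromone to flavanone); the C9 alkenylboronic acid is joined at the benzylic carbon; fluoride frees all hydroxyls.
- Side chain: Weinreb ketone, Corey–Bakshi–Shibata reduction, Negishi carboalumination/iodination, borylation.
- Stereochemistry: C2 (S) from the chiral Rh–bisphosphine catalyst; the side-chain carbinol (R) from the (S)-oxazaborolidine; the (E)-C2''=C3'' bond from syn-carboalumination, carried with retention through I, Li and B to carbon.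

Key step: step 15

Assumption: the (S)-configured biaryl bisphosphine is taken to give 2S by analogy with the (S)-BINAP/Rh enone arylation model (same face of the enone); should the sense be opposite, the enantiomeric ligand would be used.

**Route**

Step 1
Reactants: 1 5,7-dihydroxychromone
Product: 2 5-hydroxy-7-(triisopropylsilyloxy)-4H-chromen-4-one
Conditions: TIPSCl, imidazole, DMF, 0 °C → rt
Reagents that add atoms: triisopropylsilyl chloride, CC(C)[Si](Cl)(C(C)C)C(C)C
Why: The 7-OH (vinylogous acid, not hydrogen-bonded) should be silylated selectively while the 5-OH stays chelated to C4=O; standard phenol silylation.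

Step 2
Reactants: 2 5-hydroxy-7-(triisopropylsilyloxy)-4H-chromen-4-one
Product: 3 5-hydroxy-6-iodo-7-(triisopropylsilyloxy)-4H-chromen-4-one
Conditions: BnNMe3·ICl2, CaCO3, CH2Cl2/MeOH, rt
Reagents that add atoms: benzyltrimethylammonium dichloroiodate, C[N+](C)(C)Cc1ccccc1.Cl[I-]Cl
Why: Electrophilic aromatic iodination is directed ortho to the only free phenol, so iodine should enter at C6 (between O5 and O7) and not at C8, the selectivity known for 5-hydroxy-7-alkoxy chromones and flavones with dichloroiodate.

Step 3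
Reactants: 3 5-hydroxy-6-iodo-7-(triisopropylsilyloxy)-4H-chromen-4-one
Product: 4 5-hydroxy-6-(hydroxymethyl)-7-(triisopropylsilyloxy)-4H-chromen-4-one
Conditions: Bu3SnCH2OH, Pd(PPh3)4 (cat.), 1,4-dioxane, 90 °C
Reagents that add atoms: (tributylstannyl)methanol, CCCC[Sn](CCCC)(CCCC)CO
Why: Stille hydroxymethylation transfers CH2OH from tin to the aryl iodide under neutral conditions that leave the chromone, the free phenol and the silyl ether untouched.

Step 4
Reactants: 4 5-hydroxy-6-(hydroxymethyl)-7-(triisopropylsilyloxy)-4H-chromen-4-one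
Product: 5 7-(triisopropylsilyloxy)chromone with O5 and the C6 CH2O bridged by CMe2 (2,2-dimethyl-4H-1,3-dioxine ring fused at C5–C6)
Conditions: 2-methoxypropene, PPTS (cat.), CH2Cl2, 0 °C → rt
Reagents that add atoms: 2-methoxypropene, C=C(C)OC
Why: Acid-catalysed acetalisation of the ortho-hydroxybenzyl alcohol closes the six-membered salicyl-alcohol acetonide, which masks the 5-OH and stores the benzylic C–O bond as a latent ortho-quinone methide.

Step 5
Reactants: 6 5-bromo-2-hydroxy-3-methoxybenzaldehyde
Product: 8 5-bromo-3-methoxybenzene-1,2-diol, via aryl formate 7 (not isolated)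
Conditions: 30% H2O2, aq. NaOH, THF/H2O, 0 °C → rt, N2; then HCl
Reagents that add atoms: hydrogen peroxide, OO
Why: Dakin oxidation, in which hydroperoxide adds to the ortho-hydroxybenzaldehyde, aryl migration gives the formate and saponification in the same flask gives the catechol.

Step 6
Reactants: 8 5-bromo-3-methoxybenzene-1,2-diol
Product: 9 5-bromo-1,2-bis(tert-butyldimethylsilyloxy)-3-methoxybenzene
Conditions: TBSCl, imidazole, DMF, rt
Reagents that add atoms: tert-butyldimethylsilyl chloride, CC(C)(C)[Si](C)(C)Cl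
Why: Standard bis-silylation of the catechol; silyl ethers are used so that all phenols can be freed at the end by buffered fluoride without base or strong acid.

Step 7
Reactants: 9 5-bromo-1,2-bis(tert-butyldimethylsilyloxy)-3-methoxybenzene
Product: 12 [3,4-bis(tert-butyldimethylsilyloxy)-5-methoxyphenyl]boronic acid, via aryllithium 10 (not isolated), via lithium aryltriisopropoxyborate 11 (not isolated)
Conditions: n-BuLi, THF, −78 °C; B(OiPr)3, −78 °C → rt; 1 M HCl to pH 5
Reagents that add atoms: triisopropyl borate, CC(C)OB(OC(C)C)OC(C)C; water, O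
Why: Bromine–lithium exchange, borylation and acidic hydrolysis of the borate; the lithium sits meta/para to the silyloxy groups, so no silyl migration is expected.

Step 8
Reactants: 5 chromone acetonide; 12 [3,4-bis(tert-butyldimethylsilyloxy)-5-methoxyphenyl]boronic acid
Product: 13 (2S)-2-[3,4-bis(tert-butyldimethylsilyloxy)-5-methoxyphenyl]-7-(triisopropylsilyloxy)chroman-4-one with the O5/C6-CH2O acetonide (2,2-dimethyl-4H-1,3-dioxine fused at C5–C6)
Conditions: [Rh(OH)(cod)]2 (cat.), (S)-MeO-F12-BIPHEP (cat.), toluene/H2O, 40 °C, no added base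
Reagents that add atoms: none
Why: Rh-catalysed asymmetric conjugate arylation (Hayashi–Miyaura reaction) of the chromone, in which the aryl–Rh(I) species carbometalates C2=C3 from the face left open by the C2-symmetric bisphosphine to set C2 as S, the oxa-π-allyl rhodium is protonated by water, and the base-free medium avoids retro-oxa-Michael opening of the flavanone.

Step 9
Reactants: 14 pent-4-ynoic acid
Product: 16 N-methoxy-N-methylpent-4-ynamide, via acyl imidazolide 15 (not isolated)
Conditions: CDI, CH2Cl2, rt; then MeNHOMe·HCl, rt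
Reagents that add atoms: N,O-dimethylhydroxylamine hydrochloride, CNOC.Cl
Why: Activation of the acid as the acyl imidazolide and aminolysis give the Weinreb amide, a standard amide coupling that tolerates the terminal alkyne.

Step 10
Reactants: 16 N-methoxy-N-methylpent-4-ynamide; 17 isopropenylmagnesium bromide
Product: 19 2-methylhept-1-en-6-yn-3-one, via magnesium hemiaminal chelate 18 (not isolated)
Conditions: 17 (2.5 equiv), THF, −20 → 0 °C; inverse quench into cold 1 M HCl
Reagents that add atoms: none
Why: Weinreb ketone synthesis, in which the chelated tetrahedral intermediate prevents over-addition, excess Grignard covers deprotonation of the alkyne C–H and the inverse acidic quench suppresses aza-Michael addition of the liberated hydroxylamine to the enone.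

Step 11
Reactants: 19 2-methylhept-1-en-6-yn-3-one
Product: 21 (3R)-2-methylhept-1-en-6-yn-3-ol, via alkoxyborane 20 (not isolated)
Conditions: (S)-Me-CBS (cat.), catecholborane, toluene, −78 °C; aq. work-up
Reagents that add atoms: none
Why: Corey–Bakshi–Shibata reduction in which the isopropenyl group acts as the large substituent, so the (S)-oxazaborolidine should deliver hydride with the topicity of acetophenone → (R)-1-phenylethanol and give the (R)-carbinol, while catecholborane at −78 °C spares the alkyne and the alkene.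

Step 12
Reactants: 21 (3R)-2-methylhept-1-en-6-yn-3-ol
Product: 22 (3R)-3-(tert-butyldimethylsilyloxy)-2-methylhept-1-en-6-yne
Conditions: TBSCl, imidazole, DMF, rt
Reagents that add atoms: tert-butyldimethylsilyl chloride, CC(C)(C)[Si](C)(C)Cl
Why: Standard silylation of the secondary allylic alcohol, which keeps it inert to AlMe3, t-BuLi and the acidic coupling step.

Step 13
Reactants: 22 (3R)-3-(tert-butyldimethylsilyloxy)-2-methylhept-1-en-6-yne
Product: 24 (3R,6E)-3-(tert-butyldimethylsilyloxy)-7-iodo-2,6-dimethylhepta-1,6-diene, via alkenylalane 23 (not isolated)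
Conditions: AlMe3, Cp2ZrCl2 (cat.), CH2Cl2, 0 °C → rt; then I2, THF, −30 → 0 °C
Reagents that add atoms: trimethylaluminium, C[Al](C)C; iodine, II
Why: Negishi zirconium-catalysed carboalumination adds Me and Al syn across the terminal alkyne with Al on the terminal carbon, and iodinolysis with retention gives the (E)-iodide; the 1,1-disubstituted alkene and the silyl ether are inert.

Step 14
Reactants: 24 (3R,6E)-3-(tert-butyldimethylsilyloxy)-7-iodo-2,6-dimethylhepta-1,6-diene
Product: 27 [(1E,5R)-5-(tert-butyldimethylsilyloxy)-2,6-dimethylhepta-1,6-dien-1-yl]boronic acid, via alkenyllithium 25 (not isolated), via lithium alkenyltriisopropoxyborate 26 (not isolated)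
Conditions: t-BuLi (2 equiv), Et2O, −78 °C; B(OiPr)3, −78 °C → rt; 1 M HCl to pH 5
Reagents that add atoms: triisopropyl borate, CC(C)OB(OC(C)C)OC(C)C; water, O
Why: Iodine–lithium exchange and borylation of the alkenyllithium both proceed with retention of the double-bond geometry, and mild acidic hydrolysis of the borate gives the boronic acid.

Step 15
Reactants: 13 (2S)-flavanone acetonide; 27 [(1E,5R)-5-(tert-butyldimethylsilyloxy)-2,6-dimethylhepta-1,6-dien-1-yl]boronic acid
Product: 31 (2S)-2-[3,4-bis(tert-butyldimethylsilyloxy)-5-methoxyphenyl]-6-[(2E,6R)-6-(tert-butyldimethylsilyloxy)-3,7-dimethylocta-2,7-dien-1-yl]-5-hydroxy-7-(triisopropylsilyloxy)chroman-4-one, via alkenyl benzodioxaborin 28 (not isolated), via ortho-quinone methide boronate 29 (not isolated), via aryl borate 30 (not isolated)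
Conditions: 27 (1.5 equiv), (PhO)2P(O)OH (10 mol %), HFIP/CH2Cl2 (1:4), 0 °C → rt; pH 7 buffer work-up
Reagents that add atoms: none
Why: Acid-catalysed exchange of the isopropylidene acetal for the boronic acid should give the 2-alkenyl-4H-1,3,2-benzodioxaborin 28, which tethers the alkenyl group through boron to O5 and to the benzylic oxygen. Ionisation of the benzylic C–O bond, pushed by the O5, O7 and O1 lone pairs, then gives the O5-borylated ortho-quinone methide 29 (exocyclic C6=CH2 conjugated to C5=O), and the alkenyl group migrates from four-coordinate boron to the methide carbon through a six-membered B–O5–C5–C6–CH2–C(alkenyl) transition state, re-aromatising ring A to the borate 30, which is hydrolysed on work-up. The closest known reaction type is the Petasis-type 1,4-addition of alkenylboronic acids and boronates to ortho-quinone methides generated in the flask from ortho-hydroxybenzyl alcohols or ethers, with phenol-bound boron delivering the alkenyl group as in the Petasis borono-Mannich reaction of salicylaldehydes. No ring of the target is closed; the six-membered dioxaborin is a temporary ring formed by transacetalisation and destroyed in the same flask. No stereocentre is created: C2 and the side-chain carbinol are spectators under the weakly acidic, base-free conditions, and the E geometry is kept because the sp2 carbon migrates with retention. The step needs C-attack at the methide carbon over O-alkylation, over hetero-Diels–Alder trapping by the isopropenyl group and over attack by C8 of a second flavanone, which intramolecular delivery from boron on O5 and the excess boronic acid should secure, while attachment at C6 and not at C8 follows from the position of the CH2 group, installed at C6 in steps 2 and 3.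

Step 16
Reactants: 31 tetrasilyl ether of the target
Product: 32 (2S)-2-(3,4-dihydroxy-5-methoxyphenyl)-5,7-dihydroxy-6-[(2E,6R)-6-hydroxy-3,7-dimethylocta-2,7-dien-1-yl]chroman-4-one
Conditions: TBAF/AcOH (1:1, excess), THF, 0 °C → rt
Reagents that add atoms: none
Why: Fluoride cleaves the three aryl silyl ethers and the secondary alkyl silyl ether, and the acetic acid buffer keeps the phenols protonated so that the flavanone should not open to the chalcone (which would racemise C2 and interchange C6/C8) and the allylic alcohol is not ionised.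

**Compound list**

1 | 5,7-dihydroxychromone (5,7-dihydroxy-4H-chromen-4-one) | O=c1ccoc2cc(O)cc(O)c12 | starting material
2 | 5-hydroxy-7-(triisopropylsilyloxy)-4H-chromen-4-one | O=c1ccoc2cc(O[Si](C(C)C)(C(C)C)C(C)C)cc(O)c12 | intermediate
3 | 5-hydroxy-6-iodo-7-(triisopropylsilyloxy)-4H-chromen-4-one | O=c1ccoc2cc(O[Si](C(C)C)(C(C)C)C(C)C)c(I)c(O)c12 | intermediate
4 | 5-hydroxy-6-(hydroxymethyl)-7-(triisopropylsilyloxy)-4H-chromen-4-one | O=c1ccoc2cc(O[Si](C(C)C)(C(C)C)C(C)C)c(CO)c(O)c12 | intermediate
5 | chromone acetonide: 7-(triisopropylsilyloxy)chromone with O5 and the C6 CH2O bridged by CMe2 (2,2-dimethyl-4H-1,3-dioxine fused at C5–C6) | CC1(C)OCc2c(O[Si](C(C)C)(C(C)C)C(C)C)cc3occc(=O)c3c2O1 | intermediate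
6 | 5-bromo-2-hydroxy-3-methoxybenzaldehyde | O=Cc1cc(Br)cc(OC)c1O | starting material
7 | 5-bromo-2-hydroxy-3-methoxyphenyl formate | O=COc1cc(Br)cc(OC)c1O | intermediate (not isolated)
8 | 5-bromo-3-methoxybenzene-1,2-diol | Oc1cc(Br)cc(OC)c1O | intermediate
9 | 5-bromo-1,2-bis(tert-butyldimethylsilyloxy)-3-methoxybenzene | COc1cc(Br)cc(O[Si](C)(C)C(C)(C)C)c1O[Si](C)(C)C(C)(C)C | intermediate
10 | [3,4-bis(tert-butyldimethylsilyloxy)-5-methoxyphenyl]lithium | [Li]c1cc(O[Si](C)(C)C(C)(C)C)c(O[Si](C)(C)C(C)(C)C)c(OC)c1 | intermediate (not isolated)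
11 | lithium [3,4-bis(tert-butyldimethylsilyloxy)-5-methoxyphenyl]triisopropoxyborate | [Li+].CC(C)O[B-](OC(C)C)(OC(C)C)c1cc(O[Si](C)(C)C(C)(C)C)c(O[Si](C)(C)C(C)(C)C)c(OC)c1 | intermediate (not isolated)
12 | [3,4-bis(tert-butyldimethylsilyloxy)-5-methoxyphenyl]boronic acid | OB(O)c1cc(O[Si](C)(C)C(C)(C)C)c(O[Si](C)(C)C(C)(C)C)c(OC)c1 | intermediate
13 | (2S)-2-[3,4-bis(tert-butyldimethylsilyloxy)-5-methoxyphenyl]-7-(triisopropylsilyloxy)chroman-4-one with the O5/C6-CH2O acetonide | CC1(C)OCc2c(O[Si](C(C)C)(C(C)C)C(C)C)cc3c(c2O1)C(=O)C[C@@H](c2cc(O[Si](C)(C)C(C)(C)C)c(O[Si](C)(C)C(C)(C)C)c(OC)c2)O3 | intermediate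
14 | pent-4-ynoic acid | C#CCCC(=O)O | starting material
15 | 1-(pent-4-ynoyl)imidazole | C#CCCC(=O)n1ccnc1 | intermediate (not isolated)
16 | N-methoxy-N-methylpent-4-ynamide | C#CCCC(=O)N(C)OC | intermediate
17 | isopropenylmagnesium bromide (THF solution) | C=C(C)[Mg]Br | starting material
18 | bromomagnesium alkoxide of the tetrahedral adduct (N-methoxy-N-methyl hemiaminal) | C#CCCC(O[Mg]Br)(N(C)OC)C(C)=C | intermediate (not isolated)
19 | 2-methylhept-1-en-6-yn-3-one | C=C(C)C(=O)CCC#C | intermediate
20 | 2-{[(3R)-2-methylhept-1-en-6-yn-3-yl]oxy}-1,3,2-benzodioxaborole | C=C(C)[C@H](OB1Oc2ccccc2O1)CCC#C | intermediate (not isolated)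
21 | (3R)-2-methylhept-1-en-6-yn-3-ol | C=C(C)[C@H](O)CCC#C | intermediate
22 | (3R)-3-(tert-butyldimethylsilyloxy)-2-methylhept-1-en-6-yne | C=C(C)[C@H](O[Si](C)(C)C(C)(C)C)CCC#C | intermediate
23 | [(1E,5R)-5-(tert-butyldimethylsilyloxy)-2,6-dimethylhepta-1,6-dien-1-yl]dimethylalane | C=C(C)[C@H](O[Si](C)(C)C(C)(C)C)CC/C(C)=C/[Al](C)C | intermediate (not isolated)
24 | (3R,6E)-3-(tert-butyldimethylsilyloxy)-7-iodo-2,6-dimethylhepta-1,6-diene | C=C(C)[C@H](O[Si](C)(C)C(C)(C)C)CC/C(C)=C/I | intermediate
25 | [(1E,5R)-5-(tert-butyldimethylsilyloxy)-2,6-dimethylhepta-1,6-dien-1-yl]lithium | C=C(C)[C@H](O[Si](C)(C)C(C)(C)C)CC/C(C)=C/[Li] | intermediate (not isolated)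
26 | lithium [(1E,5R)-5-(tert-butyldimethylsilyloxy)-2,6-dimethylhepta-1,6-dien-1-yl]triisopropoxyborate | [Li+].C=C(C)[C@H](O[Si](C)(C)C(C)(C)C)CC/C(C)=C/[B-](OC(C)C)(OC(C)C)OC(C)C | intermediate (not isolated)
27 | [(1E,5R)-5-(tert-butyldimethylsilyloxy)-2,6-dimethylhepta-1,6-dien-1-yl]boronic acid | C=C(C)[C@H](O[Si](C)(C)C(C)(C)C)CC/C(C)=C/B(O)O | intermediate
28 | 2-alkenyl-4H-1,3,2-dioxaborine fused at C5–C6 of the (2S)-flavanone (boron bridging O5 and the C6 CH2O, carrying the (1E,5R)-alkenyl group) | C=C(C)[C@H](O[Si](C)(C)C(C)(C)C)CC/C(C)=C/B1OCc2c(O[Si](C(C)C)(C(C)C)C(C)C)cc3c(c2O1)C(=O)C[C@@H](c2cc(O[Si](C)(C)C(C)(C)C)c(O[Si](C)(C)C(C)(C)C)c(OC)c2)O3 | intermediate (not isolated)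
29 | O5-borylated ortho-quinone methide (exocyclic C6=CH2, C5=O bound to the alkenyl(dihydroxy)borate) | C=C(C)[C@H](O[Si](C)(C)C(C)(C)C)CC/C(C)=C/[B-](O)(O)[O+]=C1C(=C)C(O[Si](C(C)C)(C(C)C)C(C)C)=CC2=C1C(=O)C[C@@H](c1cc(O[Si](C)(C)C(C)(C)C)c(O[Si](C)(C)C(C)(C)C)c(OC)c1)O2 | intermediate (not isolated)
30 | 5-O-dihydroxyboryl ester of 31 | C=C(C)[C@H](O[Si](C)(C)C(C)(C)C)CC/C(C)=C/Cc1c(O[Si](C(C)C)(C(C)C)C(C)C)cc2c(c1OB(O)O)C(=O)C[C@@H](c1cc(O[Si](C)(C)C(C)(C)C)c(O[Si](C)(C)C(C)(C)C)c(OC)c1)O2 | intermediate (not isolated)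
31 | (2S)-2-[3,4-bis(tert-butyldimethylsilyloxy)-5-methoxyphenyl]-6-[(2E,6R)-6-(tert-butyldimethylsilyloxy)-3,7-dimethylocta-2,7-dien-1-yl]-5-hydroxy-7-(triisopropylsilyloxy)chroman-4-one | C=C(C)[C@H](O[Si](C)(C)C(C)(C)C)CC/C(C)=C/Cc1c(O[Si](C(C)C)(C(C)C)C(C)C)cc2c(c1O)C(=O)C[C@@H](c1cc(O[Si](C)(C)C(C)(C)C)c(O[Si](C)(C)C(C)(C)C)c(OC)c1)O2 | intermediate
32 | (2S)-2-(3,4-dihydroxy-5-methoxyphenyl)-5,7-dihydroxy-6-[(2E,6R)-6-hydroxy-3,7-dimethylocta-2,7-dien-1-yl]chroman-4-one | C=C(C)[C@H](O)CC/C(C)=C/Cc1c(O)cc2c(c1O)C(=O)C[C@@H](c1cc(O)c(O)c(OC)c1)O2 | target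

**Step count and risks**

Total steps: 16. Longest linear sequence: 8 steps (14 → 16 → 19 → 21 → 22 → 24 → 27 → 31 → 32; steps 9–16).

Steps most likely to fail:

1. Step 15. The quinone methide may be consumed by attack of C8 of a second flavanone (methylene-bridged dimers) or by O-alkylation before the alkenyl group is transferred, or the boronic acid may protodeboronate under the acid. The fallback replaces the quinone-methide event by a palladium cross-coupling at the same bond and sets out from 13. Aqueous AcOH/THF at rt would cleave the acetal to the (2S)-5-hydroxy-6-(hydroxymethyl) flavanone F1, used crude. Methyl chloroformate, pyridine and DMAP in CH2Cl2 at 0 °C would then give the bis(methyl carbonate) F2. A base-free Suzuki–Miyaura coupling of the benzylic carbonate with 27 ([Pd(η3-C3H5)(cod)]BF4, bis(diphenylphosphino)pentane, toluene, 80 °C), running through an η3-benzylpalladium methoxide, should give the 5-O-methoxycarbonyl coupling product F3. Brief ammonolysis (NH3/MeOH, 0 °C) would free the 5-OH and come back to the route at 31.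

2. Step 8. Carbometalation of the electron-rich, trisubstituted chromone may be slow, or the facial selectivity may be insufficient. The fallback trades catalyst-controlled addition for a kinetic resolution and sets out from 5 and 12. Achiral Pd(OCOCF3)2/2,2'-bipyridine-catalysed conjugate addition in aqueous 1,2-dichloroethane at 60 °C should give the racemic flavanone acetonide F4. A Noyori-type asymmetric transfer hydrogenation (Cp*RhCl(TsDPEN), the antipode that reduces the (2R)-ketone faster, HCO2H/Et3N, EtOAc, rt, stopped near half conversion) would reduce the (2R)-enantiomer to the (2R,4R)-cis-flavan-4-ol F5. The unreduced (2S)-ketone, separated by chromatography, is 13, where the fallback comes back to the route.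

3. Step 3. Transmetalation at the iodide flanked by OH and OTIPS may be slow, protodeiodination may compete, and the new benzylic hydroxyl may be lost through quinone-methide formation at 90 °C. The fallback avoids the halide altogether and sets out from 2 (bypassing step 2 as well). Boron-templated ortho-hydroxymethylation (PhB(OH)2, paraformaldehyde, cat. propionic acid, toluene, reflux with water removal) can only reach C6, the single free position ortho to the 5-OH, and should give the 2-phenyl-4H-1,3,2-dioxaborine-fused chromone F6. Transesterification with propane-1,3-diol would release 4, where the fallback comes back to the route.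

Further compounds
F1 | step 15 | (2S)-2-[3,4-bis(tert-butyldimethylsilyloxy)-5-methoxyphenyl]-5-hydroxy-6-(hydroxymethyl)-7-(triisopropylsilyloxy)chroman-4-one | OCc1c(O[Si](C(C)C)(C(C)C)C(C)C)cc2c(c1O)C(=O)C[C@@H](c1cc(O[Si](C)(C)C(C)(C)C)c(O[Si](C)(C)C(C)(C)C)c(OC)c1)O2
F2 | step 15 | bis(methyl carbonate) of F1 (5-OCO2Me and 6-CH2OCO2Me) | COC(=O)OCc1c(O[Si](C(C)C)(C(C)C)C(C)C)cc2c(c1OC(=O)OC)C(=O)C[C@@H](c1cc(O[Si](C)(C)C(C)(C)C)c(O[Si](C)(C)C(C)(C)C)c(OC)c1)O2
F3 | step 15 | 5-O-methoxycarbonyl derivative of 31 | C=C(C)[C@H](O[Si](C)(C)C(C)(C)C)CC/C(C)=C/Cc1c(O[Si](C(C)C)(C(C)C)C(C)C)cc2c(c1OC(=O)OC)C(=O)C[C@@H](c1cc(O[Si](C)(C)C(C)(C)C)c(O[Si](C)(C)C(C)(C)C)c(OC)c1)O2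
F4 | step 8 | racemic form of 13 | CC1(C)OCc2c(O[Si](C(C)C)(C(C)C)C(C)C)cc3c(c2O1)C(=O)CC(c2cc(O[Si](C)(C)C(C)(C)C)c(O[Si](C)(C)C(C)(C)C)c(OC)c2)O3
F5 | step 8 | (2R,4R)-cis-flavan-4-ol from the (2R)-enantiomer of F4 | CC1(C)OCc2c(O[Si](C(C)C)(C(C)C)C(C)C)cc3c(c2O1)[C@H](O)C[C@H](c2cc(O[Si](C)(C)C(C)(C)C)c(O[Si](C)(C)C(C)(C)C)c(OC)c2)O3
F6 | step 3 | 2-phenyl-4H-1,3,2-dioxaborine fused at C5–C6 of 7-(triisopropylsilyloxy)chromone (boron bridging O5 and the C6 CH2O) | O=c1ccoc2cc(O[Si](C(C)C)(C(C)C)C(C)C)c3c(c12)OB(c1ccccc1)OC3
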